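## Structural features

Artoindonesianin Q (16) is a flavone. Ring A is fused to the pyran-4-one ring C, C2 carries the aryl ring B, and C3 carries a 3-methylbut-2-enyl (prenyl) chain. Ring A is phloroglucinol-type: O1, a hydroxyl at C5 hydrogen-bonded to the C4 carbonyl, and a methoxy group at C7. Ring B is a 2',5'-dihydroxy-4'-methoxyphenyl group, that is a para-hydroquinone. There is no stereocentre, so the only stereochemical question is the geometry of the tetrasubstituted C2=C3 bond before ring C exists. Two groups are fragile: the prenyl alkene, which acids add to or cyclise (most easily onto a free 2'-OH), and the ring B hydroquinone, which air oxidises once it is free. The real difficulty is to build the crowded C2=C3 unit and to tell five oxygens apart (two stay methylated, three end free) without strong acid or oxidant. The plan exploits the position of C4a ortho to O1 on ring A: in a 3,5-dimethoxyphenyl ether both carbons ortho to the ether oxygen are equivalent and each is activated by three oxygens, so acylation to form C4–C4a can give only one chromone. After closure only the C5 methoxy group lies peri to the C4 carbonyl, which allows its selective cleavage.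

## Logic of the disconnections

16 to 15. The two O–allyl bonds on ring B are reconnected. The hydroquinone is the most oxidisable part of 16 and its 2'-OH is the group that would add to the prenyl alkene under acid, so both are exposed only at the end. The gain is that every earlier intermediate is a robust aryl ether. The forward step must be neither acidic nor oxidising and must leave a trisubstituted alkene alone.

15 to 14. The O–H at C5 becomes O–CH3. Ring A then carries two methoxy groups besides O1 and can come from a phenol with a mirror plane, which removes every regiochemical question from the ring closure. The forward step must cleave one of four methyl ethers and spare two allyl ethers; only the C5 methoxy group can chelate with the C4 carbonyl.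

14 to 12, through 13. The C4–C4a bond is cut. Ring C opens to a carboxylic acid on a tetrasubstituted enol ether, in which rings A and B are joined only through the C3 oxygen and carbon. The forward step needs the carboxyl and the aryloxy group cis on the alkene (Z) and an activation mild enough for the prenyl group.

12 to 11. The acid is traced to its methyl ester, because an ester is needed to build the alkene. The forward hydrolysis must attack a hindered, conjugated ester without displacing the aryloxide from C3. A methyl ester is chosen over an ethyl ester for this reason.

11 to 9 and 10. The vinylic C3–O bond is cut. This is the convergent cut: it separates the symmetric phenol 10 from the three-carbon unit that carries ring B and the prenyl chain. The forward substitution must occur at a crowded sp2 carbon, at carbon and not at sulfur, and with retention of geometry.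

9 to 8. The O–S bond is cut, which turns the geometry problem into the geometry of a chelated enolate. The forward step must sulfonylate that enolate on oxygen while the metal holds both oxygens on one side.

8 to 6 and 7. The bond between C2 and the prenyl CH2 is cut at the most acidic carbon. The prenyl group then comes from simple alkylation, long before any step that could endanger it. The forward step must stop at monoalkylation on carbon.

6 to 4 and 5. The C–C bond between the acetyl carbon of 4 and the carbonyl carbon of 5 is cut (the future C3–C4 bond). The forward Claisen condensation needs excess base to hold the product as its enolate.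

4 to 3. The two O–allyl bonds are cut. Allyl is chosen over an acetal group because it survives base, anhydride activation and MgI2, and cannot leave as a stabilised cation during ring closure.

3 to 1 and 2. The aryl–acyl C–C bond is cut. The forward acylation must go para to the methoxy group of 1, which is the position that two oxygens activate and that is not flanked on both sides.

## Other disconnections considered

Alternative 1: The cut takes ring B apart at C5'–C6', C1'–C2' and C2'–C3'. It leads back to the 2-ethynylchromone A1 (2-ethynyl-5-hydroxy-7-methoxy-3-(3-methylbut-2-enyl)chromen-4-one) and the Fischer carbene complex A2 (pentacarbonyl[methoxy(1-methoxyethenyl)carbene]chromium). In the forward sense a Dötz benzannulation would insert the alkyne of A1 into the chromium–carbene bond, insert CO and close the ring by electrocyclisation. The product would be the para-methoxyphenol A3 (5-hydroxy-2-(2-hydroxy-4,5-dimethoxyphenyl)-7-methoxy-3-(3-methylbut-2-enyl)chromen-4-one).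
- In its favour: the oxygen pattern of ring B follows from the mechanism, three skeletal bonds form in one step, and ring B needs no protecting groups. On these points it is better than the chosen plan.
- Against it: A3 is not 16 but its 5'-O-methyl ether, because the carbene oxygen arrives methylated. The way on would be oxidation to the methoxyquinone A4 (2-[5-hydroxy-7-methoxy-3-(3-methylbut-2-enyl)-4-oxochromen-2-yl]-5-methoxycyclohexa-2,5-diene-1,4-dione), for example with (NH4)2Ce(NO3)6, then reduction with Na2S2O4. Both steps must spare the prenyl group and the ring A phenol.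
- Further drawbacks: the alkyne of A1 is conjugated with the electron-poor pyranone, a class expected to react less cleanly in this annulation; the chromium reagent is stoichiometric; and A1 needs a synthesis of its own that is expected to be about as long as the whole chosen route.
- Comparison: on structure the plans are equal in that each needs two steps after the key step. On mechanism the chosen plan uses a classical polar ring closure with a symmetric nucleophile, the alternative an organometallic cascade on an unfavourable alkyne. On step count the alternative is expected to be longer.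

Alternative 2: The cut is O1–C8a. It leads back to the 1,3-dione A5 (1-(2,6-difluoro-4-methoxyphenyl)-3-[4-methoxy-2,5-bis(methoxymethoxy)phenyl]-2-(3-methylbut-2-enyl)propane-1,3-dione). In the forward sense K2CO3 in DMF would form the enolate, whose oxygen next to ring B displaces one of the two ortho fluorides activated by the neighbouring carbonyl. The product would be the fluorochromone A6 (5-fluoro-7-methoxy-2-[4-methoxy-2,5-bis(methoxymethoxy)phenyl]-3-(3-methylbut-2-enyl)chromen-4-one).
- In its favour: two equivalent fluorides give the same symmetry advantage, and the closure is purely basic, so the prenyl group is not at risk in that step. No alkene geometry has to be set, and on this point it is better than the chosen plan.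
- Against it: A6 has fluorine where 16 has the C5 hydroxyl, so a second aromatic substitution with an oxygen nucleophile and its unmasking are still needed. The methoxymethyl groups must then be removed with acid, the one condition under which a free 2'-OH adds to the neighbouring prenyl alkene. A5, a 2-substituted dione with a doubly ortho-substituted aroyl group, is also open to retro-Claisen cleavage in base.
- Comparison: on mechanism the two plans are equal, since both closures are well-precedented polar reactions. On structure the chosen plan carries oxygen at C5 from the start and ends with a neutral deprotection. On step count the two are about equal, the alternative saving little once the fluorine exchange is counted.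

Alternative 3: The cut removes C4–C3 and O1–C2 together. It leads back to the aldehyde A7 (2,6-dihydroxy-4-methoxybenzaldehyde) and the aryl alkyne A8 (1-methoxy-2,5-bis(methoxymethoxy)-4-(5-methylhex-4-en-1-ynyl)benzene). In the forward sense [Cp*RhCl2]2 with Cu(OAc)2 would activate the formyl C–H bond under direction of a phenol. The acyl–rhodium species would add across the alkyne, with the acyl carbon bonding to the alkyl-bearing carbon, and C–O reductive elimination would close ring C; Cu(OAc)2 reoxidises the rhodium. The product would be A9 (5-hydroxy-7-methoxy-2-[4-methoxy-2,5-bis(methoxymethoxy)phenyl]-3-(3-methylbut-2-enyl)chromen-4-one).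
- In its favour: it is the most convergent plan. The C5 hydroxyl arrives free, no alkene geometry is involved, and the expected regiochemistry (aryl next to oxygen) is the one needed. In step count and in structural directness it is clearly better than the chosen plan.
- Against it: the alkyne of A8 is a skipped enyne whose CH2 group is both allylic and propargylic, so isomerisation to an allene or a conjugated enyne is likely under hot acetate and metal. Its aryl group is ortho-substituted, which should slow insertion and may erode regioselectivity. The second phenol of A7 and decarbonylation of the acyl–metal species are further liabilities. A9 must be unmasked with acid, with the same risk to the prenyl group as in alternative 2.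
- Comparison: the alternative wins on step economy and loses on predictability. The chosen plan is preferred because each of its steps has a close classical counterpart and its last step is neutral.

Key step: step 8

Remark on the chemistry: compounds 1, 2, 5, 7 and 10 and all reagents are taken as commercial. Z in 9, 11, 12 and 13 means that the oxygen substituent on C3 and the carboxyl-derived carbon lie on the same side of the double bond, the geometry the ring closure needs.

## Route

Step 1
Reactants: 1 methoxyhydroquinone (2-methoxybenzene-1,4-diol); 2 acetic acid
Product: 3 1-(2,5-dihydroxy-4-methoxyphenyl)ethanone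
Conditions: BF3·OEt2, AcOH (neat), 90 °C; then ice-water
Reagents that add atoms: none
Why: Friedel–Crafts C-acetylation of a phenol (BF3-mediated, Fries-type) should go to C5 of 1, the only ring carbon that is ortho to a hydroxyl, para to the methoxy group and not flanked by two substituents; chelation of the ortho-hydroxy ketone stops a second acylation.

Step 2
Reactants: 3 1-(2,5-dihydroxy-4-methoxyphenyl)ethanone
Product: 4 1-[2,5-bis(allyloxy)-4-methoxyphenyl]ethanone
Conditions: allyl bromide, K2CO3, DMF, 60 °C
Reagents that add atoms: allyl bromide, C=CCBr
Why: Williamson ether synthesis on both phenols, with warm DMF for the chelated 2-OH; allyl ethers tolerate base, anhydride activation and MgI2 and are removed under neutral conditions at the end.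

Step 3
Reactants: 4 1-[2,5-bis(allyloxy)-4-methoxyphenyl]ethanone; 5 dimethyl carbonate
Product: 6 methyl 3-[2,5-bis(allyloxy)-4-methoxyphenyl]-3-oxopropanoate
Conditions: NaH, THF, reflux; then cold 1 M HCl
Reagents that add atoms: none
Why: Crossed Claisen condensation of the methyl ketone enolate with a non-enolisable carbonate, driven by deprotonation of the β-keto ester by the second equivalent of NaH; the methyl ester is chosen because it is the easier one to hydrolyse in step 7.

Step 4
Reactants: 6 methyl 3-[2,5-bis(allyloxy)-4-methoxyphenyl]-3-oxopropanoate; 7 prenyl bromide (1-bromo-3-methylbut-2-ene)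
Product: 8 methyl 2-[2,5-bis(allyloxy)-4-methoxybenzoyl]-5-methylhex-4-enoate (racemic)
Conditions: K2CO3, acetone, 50 °C
Reagents that add atoms: none
Why: SN2 C-alkylation of the stabilised β-keto ester enolate by a soft allylic bromide; a weak heterogeneous base and one equivalent of 7 favour monoalkylation at carbon, and the new α-stereocentre is racemic and is erased in step 5.

Step 5
Reactants: 8 methyl 2-[2,5-bis(allyloxy)-4-methoxybenzoyl]-5-methylhex-4-enoate
Product: 9 methyl (Z)-3-[2,5-bis(allyloxy)-4-methoxyphenyl]-2-(3-methylbut-2-enyl)-3-(trifluoromethylsulfonyloxy)prop-2-enoate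
Conditions: NaH, CH2Cl2, 0 °C; then Tf2O, −78 → 0 °C
Reagents that add atoms: trifluoromethanesulfonic anhydride, O=S(=O)(OS(=O)(=O)C(F)(F)F)C(F)(F)F
Why: O-sulfonylation of a β-keto ester enolate; in a non-coordinating solvent sodium bridges the enolate oxygen and the ester carbonyl, so the two oxygens are cis and trapping should give the Z enol triflate.

Step 6
Reactants: 9 methyl (Z)-3-[2,5-bis(allyloxy)-4-methoxyphenyl]-2-(3-methylbut-2-enyl)-3-(trifluoromethylsulfonyloxy)prop-2-enoate; 10 3,5-dimethoxyphenol
Product: 11 methyl (Z)-3-[2,5-bis(allyloxy)-4-methoxyphenyl]-3-(3,5-dimethoxyphenoxy)-2-(3-methylbut-2-enyl)prop-2-enoate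
Conditions: Cs2CO3, DMF, 0 °C → rt
Reagents that add atoms: none
Why: Nucleophilic vinylic substitution by addition–elimination on a vinylogous acyl triflate: the phenoxide adds to C3 and the ester enolate should expel triflate faster than the C2–C3 bond turns over, so retention is expected and the aryloxy group ends cis to the ester.

Step 7
Reactants: 11 methyl (Z)-3-[2,5-bis(allyloxy)-4-methoxyphenyl]-3-(3,5-dimethoxyphenoxy)-2-(3-methylbut-2-enyl)prop-2-enoate
Product: 12 (Z)-3-[2,5-bis(allyloxy)-4-methoxyphenyl]-3-(3,5-dimethoxyphenoxy)-2-(3-methylbut-2-enyl)prop-2-enoic acid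
Conditions: LiOH·H2O, THF/MeOH/H2O, 45 °C; then 1 M HCl to pH 3, 0 °C
Reagents that add atoms: lithium hydroxide, [Li+].[OH-]
Why: Saponification by acyl–oxygen cleavage of a methyl ester; C3 is shielded by an ortho-substituted aryl group and the prenyl chain, so attack at the ester carbonyl should outrun conjugate attack, and the carboxylate formed is inert to further base.

Step 8
Reactants: 12 (Z)-3-[2,5-bis(allyloxy)-4-methoxyphenyl]-3-(3,5-dimethoxyphenoxy)-2-(3-methylbut-2-enyl)prop-2-enoic acid
Product: 14 2-[2,5-bis(allyloxy)-4-methoxyphenyl]-5,7-dimethoxy-3-(3-methylbut-2-enyl)chromen-4-one, via mixed trifluoroacetic anhydride 13 (not isolated)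
Conditions: (CF3CO)2O, 2,6-di-tert-butyl-4-methylpyridine, CH2Cl2 (0.02 M), 0 °C → rt
Reagents that add atoms: none
Why: The acid and (CF3CO)2O give the mixed anhydride 13, which reacts as an acylium ion whose charge is shared with the C3 aryloxy oxygen; the carbon ortho to that oxygen on the dimethoxyphenoxy ring attacks the acyl carbon and the hindered pyridine removes the proton from the arenium ion. This is an intramolecular Friedel–Crafts acylation, the ring-forming event of the Ruhemann-type chromone synthesis from β-aryloxyacrylic acids, run with anhydride activation in place of strong protic acid. Ring C closes by C–C bond formation between the acyl carbon (C4) and the arene carbon (C4a) through a six-membered transition state that already contains O1, C2 and C3. No stereocentre is formed. Selectivity between the rings comes from the Z alkene, which holds the acyl group next to the aryloxy ring and away from ring B, whose C6' has only one activating ortho oxygen and would need a five-membered closure. Regioselectivity on ring A needs no control, because the two ortho carbons are equivalent by symmetry and the para carbon cannot reach the acyl group. The prenyl alkene should survive because no free strong acid is present: the trifluoroacetic acid released is taken up by a base too hindered to intercept the acylating species.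

Step 9
Reactants: 14 2-[2,5-bis(allyloxy)-4-methoxyphenyl]-5,7-dimethoxy-3-(3-methylbut-2-enyl)chromen-4-one
Product: 15 2-[2,5-bis(allyloxy)-4-methoxyphenyl]-5-hydroxy-7-methoxy-3-(3-methylbut-2-enyl)chromen-4-one
Conditions: MgI2·OEt2, THF/toluene, 60 °C; then cold 0.5 M HCl
Reagents that add atoms: none
Why: Chelation-controlled ether cleavage: magnesium binds the C4 carbonyl and the C5 oxygen in a six-membered chelate, which activates that methyl group alone for SN2 attack by iodide; the other methoxy and allyloxy groups cannot chelate and should stay.

Step 10
Reactants: 15 2-[2,5-bis(allyloxy)-4-methoxyphenyl]-5-hydroxy-7-methoxy-3-(3-methylbut-2-enyl)chromen-4-one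
Product: 16 artoindonesianin Q, 2-(2,5-dihydroxy-4-methoxyphenyl)-5-hydroxy-7-methoxy-3-(3-methylbut-2-enyl)chromen-4-one
Conditions: Pd(PPh3)4 (5 mol %), morpholine, degassed THF, rt, argon
Reagents that add atoms: none
Why: Tsuji–Trost-type deallylation: zerovalent palladium ionises each allyl aryl ether to an allylpalladium cation and the phenoxide, and morpholine takes the allyl group; the prenyl chain is not an allylic electrophile, and the neutral, oxygen-free medium protects the hydroquinone and avoids acid-induced cyclisation.

## Compound list

1 | methoxyhydroquinone (2-methoxybenzene-1,4-diol) | COc1cc(O)ccc1O | starting material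
2 | acetic acid | CC(=O)O | starting material
3 | 1-(2,5-dihydroxy-4-methoxyphenyl)ethanone | CC(=O)c1cc(O)c(OC)cc1O | intermediate
4 | 1-[2,5-bis(allyloxy)-4-methoxyphenyl]ethanone | CC(=O)c1cc(OCC=C)c(OC)cc1OCC=C | intermediate
5 | dimethyl carbonate | COC(=O)OC | starting material
6 | methyl 3-[2,5-bis(allyloxy)-4-methoxyphenyl]-3-oxopropanoate | COC(=O)CC(=O)c1cc(OCC=C)c(OC)cc1OCC=C | intermediate
7 | prenyl bromide (1-bromo-3-methylbut-2-ene) | CC(C)=CCBr | starting material
8 | methyl 2-[2,5-bis(allyloxy)-4-methoxybenzoyl]-5-methylhex-4-enoate (racemic) | COC(=O)C(CC=C(C)C)C(=O)c1cc(OCC=C)c(OC)cc1OCC=C | intermediate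
9 | methyl (Z)-3-[2,5-bis(allyloxy)-4-methoxyphenyl]-2-(3-methylbut-2-enyl)-3-(trifluoromethylsulfonyloxy)prop-2-enoate | COC(=O)/C(CC=C(C)C)=C(\OS(=O)(=O)C(F)(F)F)c1cc(OCC=C)c(OC)cc1OCC=C | intermediate
10 | 3,5-dimethoxyphenol | COc1cc(O)cc(OC)c1 | starting material
11 | methyl (Z)-3-[2,5-bis(allyloxy)-4-methoxyphenyl]-3-(3,5-dimethoxyphenoxy)-2-(3-methylbut-2-enyl)prop-2-enoate | COC(=O)/C(CC=C(C)C)=C(\Oc1cc(OC)cc(OC)c1)c1cc(OCC=C)c(OC)cc1OCC=C | intermediate
12 | (Z)-3-[2,5-bis(allyloxy)-4-methoxyphenyl]-3-(3,5-dimethoxyphenoxy)-2-(3-methylbut-2-enyl)prop-2-enoic acid | OC(=O)/C(CC=C(C)C)=C(\Oc1cc(OC)cc(OC)c1)c1cc(OCC=C)c(OC)cc1OCC=C | intermediate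
13 | (Z)-3-[2,5-bis(allyloxy)-4-methoxyphenyl]-3-(3,5-dimethoxyphenoxy)-2-(3-methylbut-2-enyl)prop-2-enoic trifluoroacetic anhydride | O=C(OC(=O)C(F)(F)F)/C(CC=C(C)C)=C(\Oc1cc(OC)cc(OC)c1)c1cc(OCC=C)c(OC)cc1OCC=C | intermediate (not isolated)
14 | 2-[2,5-bis(allyloxy)-4-methoxyphenyl]-5,7-dimethoxy-3-(3-methylbut-2-enyl)chromen-4-one | COc1cc(OC)c2c(=O)c(CC=C(C)C)c(-c3cc(OCC=C)c(OC)cc3OCC=C)oc2c1 | intermediate
15 | 2-[2,5-bis(allyloxy)-4-methoxyphenyl]-5-hydroxy-7-methoxy-3-(3-methylbut-2-enyl)chromen-4-one | COc1cc(O)c2c(=O)c(CC=C(C)C)c(-c3cc(OCC=C)c(OC)cc3OCC=C)oc2c1 | intermediate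
16 | artoindonesianin Q, 2-(2,5-dihydroxy-4-methoxyphenyl)-5-hydroxy-7-methoxy-3-(3-methylbut-2-enyl)chromen-4-one | COc1cc(O)c2c(=O)c(CC=C(C)C)c(-c3cc(O)c(OC)cc3O)oc2c1 | target

## Step count and least certain steps

Total step count: 10. Longest linear sequence: 10 steps (1 to 16); compounds 2, 5, 7 and 10 enter as purchased materials.

Step 8 (key step). The buffered mixed anhydride 13 may be too weak an electrophile, so that the reaction stalls. If acid is then admitted, protonation of the prenyl alkene and capture of the cation by the carboxyl oxygen can compete. Any E isomer carried in could acylate towards ring B, although rotation about C2–C3 in the oxygen-stabilised acylium ion should return part of it to the productive geometry. Trifluoroacetylation of the very electron-rich ring is a further possible diversion.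

The fallback forms the same bond by an anionic route and sets out from 9 and 10. Ortho-bromination of 10 (N-bromosuccinimide, catalytic i-Pr2NH, CH2Cl2, 0 °C) would give 2-bromo-3,5-dimethoxyphenol F1. Substitution on 9 as in step 6 would give methyl (Z)-3-[2,5-bis(allyloxy)-4-methoxyphenyl]-3-(2-bromo-3,5-dimethoxyphenoxy)-2-(3-methylbut-2-enyl)prop-2-enoate F2. Bromine–lithium exchange with n-BuLi in THF at −100 °C, followed by attack of the aryllithium on the neighbouring ester (Parham cyclisation), should close ring C and return to the route at 14. The bromine fixes the regiochemistry, no acid is used, and step 7 is also bypassed.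

Step 6. The phenoxide may attack sulfur and not C3, transferring the triflyl group and regenerating the keto ester enolate. Addition at the congested C3 may be slow, and reversible phenoxide addition may scramble the alkene geometry.

Step 7. Hydroxide may add to C3 and expel the aryloxide, followed by decarboxylation, while attack at the hindered conjugated ester carbonyl is slow.

The fallback replaces hydrolysis by fluoride-induced fragmentation and sets out from 8.
- Transesterification with 2-(trimethylsilyl)ethanol (toluene, 110 °C, methanol distilled off) would give 2-(trimethylsilyl)ethyl 2-[2,5-bis(allyloxy)-4-methoxybenzoyl]-5-methylhex-4-enoate F3.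
- Triflation as in step 5 would give 2-(trimethylsilyl)ethyl (Z)-3-[2,5-bis(allyloxy)-4-methoxyphenyl]-2-(3-methylbut-2-enyl)-3-(trifluoromethylsulfonyloxy)prop-2-enoate F4.
- Substitution with 10 as in step 6 would give 2-(trimethylsilyl)ethyl (Z)-3-[2,5-bis(allyloxy)-4-methoxyphenyl]-3-(3,5-dimethoxyphenoxy)-2-(3-methylbut-2-enyl)prop-2-enoate F5.
- (n-Bu)4NF in THF at rt, then mild acidification, would return to the route at 12.

Step 9. The Lewis acid may also cleave the allyl aryl ethers or induce their sigmatropic shift onto the free ring B positions, in competition with the chelation-directed demethylation.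

The fallback reverses the end game and sets out from 14. Deallylation as in step 10 (Pd(PPh3)4, morpholine, degassed THF) would give 2-(2,5-dihydroxy-4-methoxyphenyl)-5,7-dimethoxy-3-(3-methylbut-2-enyl)chromen-4-one F6. Treatment with excess MgI2·OEt2 (THF/toluene, 60 °C, argon), now with no allyl ether present, should cleave the chelated C5 methyl ether and return to the route at 16.

## Further compounds

F1 | step 8 | 2-bromo-3,5-dimethoxyphenol | COc1cc(O)c(Br)c(OC)c1
F2 | step 8 | methyl (Z)-3-[2,5-bis(allyloxy)-4-methoxyphenyl]-3-(2-bromo-3,5-dimethoxyphenoxy)-2-(3-methylbut-2-enyl)prop-2-enoate | COC(=O)/C(CC=C(C)C)=C(\Oc1cc(OC)cc(OC)c1Br)c1cc(OCC=C)c(OC)cc1OCC=C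
F3 | step 7 | 2-(trimethylsilyl)ethyl 2-[2,5-bis(allyloxy)-4-methoxybenzoyl]-5-methylhex-4-enoate (racemic) | C[Si](C)(C)CCOC(=O)C(CC=C(C)C)C(=O)c1cc(OCC=C)c(OC)cc1OCC=C
F4 | step 7 | 2-(trimethylsilyl)ethyl (Z)-3-[2,5-bis(allyloxy)-4-methoxyphenyl]-2-(3-methylbut-2-enyl)-3-(trifluoromethylsulfonyloxy)prop-2-enoate | C[Si](C)(C)CCOC(=O)/C(CC=C(C)C)=C(\OS(=O)(=O)C(F)(F)F)c1cc(OCC=C)c(OC)cc1OCC=C
F5 | step 7 | 2-(trimethylsilyl)ethyl (Z)-3-[2,5-bis(allyloxy)-4-methoxyphenyl]-3-(3,5-dimethoxyphenoxy)-2-(3-methylbut-2-enyl)prop-2-enoate | C[Si](C)(C)CCOC(=O)/C(CC=C(C)C)=C(\Oc1cc(OC)cc(OC)c1)c1cc(OCC=C)c(OC)cc1OCC=C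
F6 | step 9 | 2-(2,5-dihydroxy-4-methoxyphenyl)-5,7-dimethoxy-3-(3-methylbut-2-enyl)chromen-4-one | COc1cc(OC)c2c(=O)c(CC=C(C)C)c(-c3cc(O)c(OC)cc3O)oc2c1
A1 | alternative 1 | 2-ethynyl-5-hydroxy-7-methoxy-3-(3-methylbut-2-enyl)chromen-4-one | COc1cc(O)c2c(=O)c(CC=C(C)C)c(C#C)oc2c1
A2 | alternative 1 | pentacarbonyl[methoxy(1-methoxyethenyl)carbene]chromium | COC(=C)C(OC)=[Cr](=C=O)(=C=O)(=C=O)(=C=O)=C=O
A3 | alternative 1 | 5-hydroxy-2-(2-hydroxy-4,5-dimethoxyphenyl)-7-methoxy-3-(3-methylbut-2-enyl)chromen-4-one | COc1cc(O)c2c(=O)c(CC=C(C)C)c(-c3cc(OC)c(OC)cc3O)oc2c1
A4 | alternative 1 | 2-[5-hydroxy-7-methoxy-3-(3-methylbut-2-enyl)-4-oxochromen-2-yl]-5-methoxycyclohexa-2,5-diene-1,4-dione | COc1cc(O)c2c(=O)c(CC=C(C)C)c(C3=CC(=O)C(OC)=CC3=O)oc2c1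
A5 | alternative 2 | 1-(2,6-difluoro-4-methoxyphenyl)-3-[4-methoxy-2,5-bis(methoxymethoxy)phenyl]-2-(3-methylbut-2-enyl)propane-1,3-dione | COCOc1cc(OC)c(OCOC)cc1C(=O)C(CC=C(C)C)C(=O)c1c(F)cc(OC)cc1F
A6 | alternative 2 | 5-fluoro-7-methoxy-2-[4-methoxy-2,5-bis(methoxymethoxy)phenyl]-3-(3-methylbut-2-enyl)chromen-4-one | COc1cc(F)c2c(=O)c(CC=C(C)C)c(-c3cc(OCOC)c(OC)cc3OCOC)oc2c1
A7 | alternative 3 | 2,6-dihydroxy-4-methoxybenzaldehyde | COc1cc(O)c(C=O)c(O)c1
A8 | alternative 3 | 1-methoxy-2,5-bis(methoxymethoxy)-4-(5-methylhex-4-en-1-ynyl)benzene | COCOc1cc(OC)c(OCOC)cc1C#CCC=C(C)C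
A9 | alternative 3 | 5-hydroxy-7-methoxy-2-[4-methoxy-2,5-bis(methoxymethoxy)phenyl]-3-(3-methylbut-2-enyl)chromen-4-one | COc1cc(O)c2c(=O)c(CC=C(C)C)c(-c3cc(OCOC)c(OC)cc3OCOC)oc2c1
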